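Ring A of the target carries the ether oxygen O1 (on C8a) and the ketone carbon C4 (on C4a) on adjacent carbons. This is the imprint of an aryne that has accepted a nucleophile at one end and an electrophile at the other. Ring C is therefore cut at O1–C8a and C4–C4a. In one operation a 3,5-dimethoxy-6-silylbenzyne takes up the carbinol oxygen of an enantiopure β-oxy ester, and its C4a anion acylates on the ester. This closes ring C with C2 untouched. The precursors are a symmetric 2,6-bis(trimethylsilyl)aryl triflate and the O-trimethylsilyl ether of ethyl (S)-3-(3,4-dimethoxyphenyl)-3-hydroxypropanoate. The surviving C8 silyl group is later exchanged for methoxyl.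

Key step: step 6

Remarks on the chemistry
- Assumption: flavanone numbering is used (O1, C2, C3, C4, C4a, C5–C8, C8a; ring A benzo, ring B the C2 aryl, ring C the pyranone). Reagents carry no numbers.
- Configuration: the target is 2S. The carbinol carbon of 10 becomes C2 with its C–O bond intact. The order O > aryl > CH2 > H holds from 10 to 17, so S is kept in space and in name.
- Oxygen partner: fluoride does not deprotonate an aliphatic hydroxyl. The alcohol would add as a hydrogen-bonded neutral species and pass its proton to the neighbouring C4a anion, which stops at the open aryl ether. The oxygen is therefore introduced as silyl ether 11, so the flask holds no O–H proton.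
- Ring A phenol: it is carried as a secondary (N-isopropyl) carbamate. This group leaves by E1cB at N–H, so the two flanking silyl groups do not block its removal, and the acid-labile bis-silyl phenol is never isolated.
- Endgame: in 13 the C2–O1 bond is a 3,4-dimethoxybenzylic aryl ether β to a ketone.
  - Boron trihalides could ionise this bond, trap the opened chalcone as a boron chelate and strip the peri 5-methoxyl.
  - Carbonate with an alkyl halide opens ring C by retro-oxa-Michael reaction.
  - Silicon is therefore exchanged through iodine and boron under soft, near-neutral conditions, and the last methyl group is put on by a Mitsunobu reaction.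

Step 1
Reactants: 1 3,5-dimethoxyphenol
Product: 2 3,5-dimethoxyphenyl isopropylcarbamate
Conditions: i-PrNCO, Et3N (cat.), CH2Cl2, rt
Reagents that add atoms: isopropyl isocyanate CC(C)N=C=O
Why: Base-catalysed addition of the phenol O–H across the isocyanate gives the secondary carbamate, a strong directing group for ortho-metalation that can later be removed at N–H whatever the crowding at the ring.

Step 2
Reactants: 2 3,5-dimethoxyphenyl isopropylcarbamate
Product: 6 3,5-dimethoxy-2,6-bis(trimethylsilyl)phenyl isopropylcarbamate, via N-silyl carbamate 3 (not isolated), via C2-silyl N-silyl carbamate 4 (not isolated), via C2,C6-bis-silyl N-silyl carbamate 5 (not isolated)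
Conditions: TMSOTf, TMEDA, Et2O, 0 °C to rt; n-BuLi (2.1 equiv), TMEDA, −78 °C, then TMSCl (1.05 equiv); n-BuLi (1.3 equiv), −78 °C, then TMSCl (2 equiv), to rt; aq NaHCO3
Reagents that add atoms: chlorotrimethylsilane C[Si](C)(C)Cl (both C–Si groups); trimethylsilyl triflate C[Si](C)(C)OS(=O)(=O)C(F)(F)F (N–Si of 3 to 5 only)
Why: Directed ortho-metalation: after transient N-silylation the carbamate, reinforced by the meta methoxyl, directs lithiation first to C2 and then to C6 (each between carbamate and methoxyl) rather than to C4, each aryllithium is silylated by TMSCl, and the labile N–Si bond is hydrolysed in the bicarbonate work-up.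

Step 3
Reactants: 6 3,5-dimethoxy-2,6-bis(trimethylsilyl)phenyl isopropylcarbamate
Product: 8 3,5-dimethoxy-2,6-bis(trimethylsilyl)phenyl trifluoromethanesulfonate, via bis-silyl phenol 7 (not isolated)
Conditions: DBU, Et2NH, MeCN, 40 °C; then PhNTf2, rt to 40 °C; Et3N-deactivated silica
Reagents that add atoms: N-phenylbis(trifluoromethanesulfonimide) O=S(=O)(N(c1ccccc1)S(=O)(=O)C(F)(F)F)C(F)(F)F
Why: DBU deprotonates N–H and the phenoxide leaves by E1cB (the isocyanate is scavenged by Et2NH as a urea), so the flanking silyl groups do not hinder cleavage, and O-sulfonylation in the same basic flask spares the protodesilylation-prone phenol 7 any handling.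

Step 4
Reactants: 9 ethyl 3-(3,4-dimethoxyphenyl)-3-oxopropanoate
Product: 10 ethyl (S)-3-(3,4-dimethoxyphenyl)-3-hydroxypropanoate
Conditions: H2 (30 bar), [RuCl(p-cymene)((R)-SEGPHOS)]Cl (0.5 mol %), EtOH, 60 °C
Reagents that add atoms: none
Why: Noyori asymmetric hydrogenation of a β-keto ester: chelation of ketone and ester oxygens to ruthenium fixes the face of hydride delivery, and the (R)-ligand, which gives (R)-3-hydroxybutanoates, delivers the same spatial sense here, named S because aryl outranks CH2CO2Et.

Step 5
Reactants: 10 ethyl (S)-3-(3,4-dimethoxyphenyl)-3-hydroxypropanoate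
Product: 11 ethyl (S)-3-(3,4-dimethoxyphenyl)-3-(trimethylsilyloxy)propanoate
Conditions: TMSCl, imidazole, CH2Cl2, 0 °C; filtration through Et3N-deactivated silica
Reagents that add atoms: chlorotrimethylsilane C[Si](C)(C)Cl
Why: Standard O-silylation of a secondary alcohol under mild base, which leaves the C–O bond at the stereocentre untouched.

Step 6
Reactants: 8 3,5-dimethoxy-2,6-bis(trimethylsilyl)phenyl trifluoromethanesulfonate; 11 ethyl (S)-3-(3,4-dimethoxyphenyl)-3-(trimethylsilyloxy)propanoate
Product: 13 (S)-2-(3,4-dimethoxyphenyl)-5,7-dimethoxy-8-(trimethylsilyl)chroman-4-one, via 3,5-dimethoxy-6-(trimethylsilyl)benzyne 12 (not isolated)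
Conditions: 8 (1.3 equiv), KF, 18-crown-6 (both dried), THF (0.05 M), −20 to 0 °C; cold pH 7 phosphate buffer
Reagents that add atoms: none
Why: Proposed new method: fluoride removes either aryl silyl group of symmetric 8 with loss of triflate to give aryne 12 and also unmasks the alkoxide of 11; the oxygen adds to the aryne carbon next to silicon (future C8a), the resulting C4a carbanion attacks the ester carbonyl, and the expelled ethoxide is silylated by the next molecule of 11, which passes the alkoxide on. The closest known reaction types are the fluoride-triggered aryne annulation of salicylate esters to xanthones and the O-arylation of aliphatic alcohols by arynes; the new elements are a secondary aliphatic alkoxide and an enolisable aliphatic ester as the two reacting ends. Ring C closes by a 6-exo-trig addition–elimination at the ester carbon. No stereocentre is created, and C2 stays S because neither its C–O bond nor its C–H bond takes part. The required regioselectivity lies in the substrate: the methoxyl beside C4a (inductive withdrawal) and the silyl group beside C8a (σ-donation) distort the triple bond in the same sense, so that C8a is the more linear, more electrophilic end and the charge lands at C4a next to oxygen. The silyl ether replaces the free alcohol so that no O–H proton sits beside the C4a anion and no standing alkoxide remains to open the flavanone by retro-oxa-Michael reaction, while low temperature and dilution hold back retro-aldol cleavage of the transient alkoxide.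

Step 7
Reactants: 13 (S)-2-(3,4-dimethoxyphenyl)-5,7-dimethoxy-8-(trimethylsilyl)chroman-4-one
Product: 14 (S)-2-(3,4-dimethoxyphenyl)-8-iodo-5,7-dimethoxychroman-4-one
Conditions: ICl (1.0 equiv), NaHCO3 (solid), CH2Cl2, −78 to −20 °C; aq Na2S2O3
Reagents that add atoms: iodine monochloride ClI
Why: Electrophilic ipso-iododesilylation: attack at the silicon-bearing C8 is favoured by β-silicon stabilisation of the arenium ion and by three ortho/para oxygen donors, so it should outrun iodination at C6–H or on ring B, and the absence of base and hard Lewis acid protects C2.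

Step 8
Reactants: 14 (S)-2-(3,4-dimethoxyphenyl)-8-iodo-5,7-dimethoxychroman-4-one
Product: 16 (S)-2-(3,4-dimethoxyphenyl)-8-hydroxy-5,7-dimethoxychroman-4-one, via 8-pinacolboronate 15 (not isolated)
Conditions: HBpin, PdCl2(MeCN)2 (2 mol %), SPhos (8 mol %), Et3N, 1,4-dioxane, 60 °C; evaporate; THF–pH 7 phosphate buffer, 30% H2O2, 0 °C
Reagents that add atoms: hydrogen peroxide OO (oxygen of 16); pinacolborane CC1(C)OBOC1(C)C (boryl group of 15 only)
Why: Masuda–Miyaura borylation of the aryl iodide with pinacolborane (the bulky biarylphosphine copes with two ortho substituents and the ketone is tolerated) followed by peroxide-induced 1,2-migration of aryl from boron to oxygen, run at neutral pH so that ring C does not open.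

Step 9
Reactants: 16 (S)-2-(3,4-dimethoxyphenyl)-8-hydroxy-5,7-dimethoxychroman-4-one
Product: 17 (S)-2-(3,4-dimethoxyphenyl)-5,7,8-trimethoxychroman-4-one (target)
Conditions: MeOH, PPh3, DIAD, THF, 0 °C to rt
Reagents that add atoms: methanol CO
Why: Mitsunobu etherification: the phenoxide attacks the methoxyphosphonium ion by SN2 under essentially neutral conditions, which avoids the base and alkyl halide conditions that open flavanones to chalcones and would racemise C2.

Compound list
1 | 3,5-dimethoxyphenol | COc1cc(O)cc(OC)c1 | starting material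
2 | 3,5-dimethoxyphenyl isopropylcarbamate | COc1cc(OC(=O)NC(C)C)cc(OC)c1 | intermediate
3 | 3,5-dimethoxyphenyl N-isopropyl-N-(trimethylsilyl)carbamate | COc1cc(OC(=O)N(C(C)C)[Si](C)(C)C)cc(OC)c1 | intermediate
4 | 3,5-dimethoxy-2-(trimethylsilyl)phenyl N-isopropyl-N-(trimethylsilyl)carbamate | COc1cc(OC)c([Si](C)(C)C)c(OC(=O)N(C(C)C)[Si](C)(C)C)c1 | intermediate
5 | 3,5-dimethoxy-2,6-bis(trimethylsilyl)phenyl N-isopropyl-N-(trimethylsilyl)carbamate | COc1cc(OC)c([Si](C)(C)C)c(OC(=O)N(C(C)C)[Si](C)(C)C)c1[Si](C)(C)C | intermediate
6 | 3,5-dimethoxy-2,6-bis(trimethylsilyl)phenyl isopropylcarbamate | COc1cc(OC)c([Si](C)(C)C)c(OC(=O)NC(C)C)c1[Si](C)(C)C | intermediate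
7 | 3,5-dimethoxy-2,6-bis(trimethylsilyl)phenol (present as its DBU salt) | COc1cc(OC)c([Si](C)(C)C)c(O)c1[Si](C)(C)C | intermediate
8 | 3,5-dimethoxy-2,6-bis(trimethylsilyl)phenyl trifluoromethanesulfonate | COc1cc(OC)c([Si](C)(C)C)c(OS(=O)(=O)C(F)(F)F)c1[Si](C)(C)C | intermediate
9 | ethyl 3-(3,4-dimethoxyphenyl)-3-oxopropanoate | CCOC(=O)CC(=O)c1ccc(OC)c(OC)c1 | starting material
10 | ethyl (S)-3-(3,4-dimethoxyphenyl)-3-hydroxypropanoate | COc1ccc([C@@H](O)CC(=O)OCC)cc1OC | intermediate
11 | ethyl (S)-3-(3,4-dimethoxyphenyl)-3-(trimethylsilyloxy)propanoate | COc1ccc([C@@H](O[Si](C)(C)C)CC(=O)OCC)cc1OC | intermediate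
12 | 3,5-dimethoxy-6-(trimethylsilyl)benzyne (triple bond C1–C2) | COC1=CC(OC)=C([Si](C)(C)C)C#C1 | intermediate
13 | (S)-2-(3,4-dimethoxyphenyl)-5,7-dimethoxy-8-(trimethylsilyl)chroman-4-one | COc1ccc([C@@H]2CC(=O)c3c(OC)cc(OC)c([Si](C)(C)C)c3O2)cc1OC | intermediate
14 | (S)-2-(3,4-dimethoxyphenyl)-8-iodo-5,7-dimethoxychroman-4-one | COc1ccc([C@@H]2CC(=O)c3c(OC)cc(OC)c(I)c3O2)cc1OC | intermediate
15 | (S)-2-(3,4-dimethoxyphenyl)-5,7-dimethoxy-8-(4,4,5,5-tetramethyl-1,3,2-dioxaborolan-2-yl)chroman-4-one | COc1ccc([C@@H]2CC(=O)c3c(OC)cc(OC)c(B4OC(C)(C)C(C)(C)O4)c3O2)cc1OC | intermediate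
16 | (S)-2-(3,4-dimethoxyphenyl)-8-hydroxy-5,7-dimethoxychroman-4-one | COc1ccc([C@@H]2CC(=O)c3c(OC)cc(OC)c(O)c3O2)cc1OC | intermediate
17 | (S)-2-(3,4-dimethoxyphenyl)-5,7,8-trimethoxychroman-4-one | COc1ccc([C@@H]2CC(=O)c3c(OC)cc(OC)c(OC)c3O2)cc1OC | target

Total step count: 9. Longest linear sequence: 7 (steps 1, 2, 3, 6, 7, 8, 9); the second branch (steps 4 and 5) joins at step 6.

Steps most likely to fail

Risk 1, step 6 (the labelled step).
- What may go wrong:
  - The C4a anion may pick up a proton, from adventitious water or from the α-CH2 of its own ester, instead of acylating. The second case leads to β-elimination of the aryloxide.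
  - The transient alkoxide may undergo retro-aldol cleavage, transesterification or attack at the sulfonyl sulfur of 8.
  - Fluoride may strip the C8 silyl group.
  - Residual base may open ring C and erode the configuration at C2.
- Fallback (known chemistry), setting out from 10 and 8 and returning at 14:
  - The free alcohol 10 is O-arylated by aryne 12 (KF, 18-crown-6, THF, −20 °C). This is aryne O–H insertion of an aliphatic alcohol under the same regiocontrol. It gives ethyl (S)-3-(3,4-dimethoxyphenyl)-3-[3,5-dimethoxy-2-(trimethylsilyl)phenoxy]propanoate F1.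
  - LiOH in THF–water at 0 °C gives (S)-3-(3,4-dimethoxyphenyl)-3-[3,5-dimethoxy-2-(trimethylsilyl)phenoxy]propanoic acid F2.
  - Trifluoroacetic anhydride with 2,6-di-tert-butyl-4-methylpyridine in CH2Cl2 at 0 °C or below closes ring C by intramolecular Friedel–Crafts acylation through the mixed anhydride.
  - Of the two positions ortho to the ether oxygen, the silicon-bearing one is expected to react first (ipso-acylation), which gives (S)-2-(3,4-dimethoxyphenyl)-5,7-dimethoxychroman-4-one F3.
  - Closure at the C–H position would give 13 itself, which re-enters at step 7.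
  - F3 is iodinated with one equivalent of I2/CF3CO2Ag in CH2Cl2 at low temperature. C8 is the usual site in fully O-methylated 5,7-dioxygenated flavonoids, so this gives 14.

Risk 2, step 8.
- What may go wrong:
  - Reductive loss of iodine at the doubly ortho-substituted, electron-rich carbon.
  - Sluggish boryl transfer.
  - Protodeboronation of the 2,6-dioxygenated boronate.
  - Slow amine-induced opening of ring C at 60 °C.
- Fallback, setting out from 13 and returning at 16 (it bypasses 14):
  - Direct electrophilic ipso-borodesilylation with BCl3 in CH2Cl2 at −78 °C, with 2,6-di-tert-butyl-4-methylpyridine present as acid scavenger, gives (S)-8-(dichloroboryl)-2-(3,4-dimethoxyphenyl)-5,7-dimethoxychroman-4-one F4.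
  - The volatiles are removed cold, and the same buffered H2O2 oxidation gives 16.
  - This path exposes the 5-methoxyl and the C2–O1 bond to a hard Lewis acid, so contact time and temperature must stay minimal and the enantiomeric purity of 16 must be checked.

Risk 3, step 2.
- What may go wrong:
  - Incomplete second metalation next to the first silyl group.
  - Competing metalation at C4 between the two methoxyls.
  - Anionic ortho-Fries migration on warming.
  - Consumption of n-BuLi by leftover TMSCl.
- Fallback, setting out from 1 and returning at 8. It replaces C–H metalation by halogen–lithium exchange and retro-Brook silyl shifts: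
  - NBS (2 equiv) in CH2Cl2 at −78 to 0 °C should brominate the two less crowded positions ortho to the hydroxyl, which gives 2,6-dibromo-3,5-dimethoxyphenol F5.
  - HMDS in THF at reflux gives (2,6-dibromo-3,5-dimethoxyphenoxy)trimethylsilane F6.
  - n-BuLi in THF at −78 °C (Br–Li exchange, then O-to-C silyl migration) followed by TMSCl gives [2-bromo-3,5-dimethoxy-6-(trimethylsilyl)phenoxy]trimethylsilane F7.
  - A second n-BuLi exchange and migration gives the lithium salt of 7, which is trapped with Tf2O at −78 °C as 8.

Further compounds
F1 | step 6 | ethyl (S)-3-(3,4-dimethoxyphenyl)-3-[3,5-dimethoxy-2-(trimethylsilyl)phenoxy]propanoate | COc1ccc([C@@H](Oc2cc(OC)cc(OC)c2[Si](C)(C)C)CC(=O)OCC)cc1OC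
F2 | step 6 | (S)-3-(3,4-dimethoxyphenyl)-3-[3,5-dimethoxy-2-(trimethylsilyl)phenoxy]propanoic acid | COc1ccc([C@@H](Oc2cc(OC)cc(OC)c2[Si](C)(C)C)CC(=O)O)cc1OC
F3 | step 6 | (S)-2-(3,4-dimethoxyphenyl)-5,7-dimethoxychroman-4-one | COc1ccc([C@@H]2CC(=O)c3c(OC)cc(OC)cc3O2)cc1OC
F4 | step 8 | (S)-8-(dichloroboryl)-2-(3,4-dimethoxyphenyl)-5,7-dimethoxychroman-4-one | COc1ccc([C@@H]2CC(=O)c3c(OC)cc(OC)c(B(Cl)Cl)c3O2)cc1OC
F5 | step 2 | 2,6-dibromo-3,5-dimethoxyphenol | COc1cc(OC)c(Br)c(O)c1Br
F6 | step 2 | (2,6-dibromo-3,5-dimethoxyphenoxy)trimethylsilane | COc1cc(OC)c(Br)c(O[Si](C)(C)C)c1Br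
F7 | step 2 | [2-bromo-3,5-dimethoxy-6-(trimethylsilyl)phenoxy]trimethylsilane | COc1cc(OC)c([Si](C)(C)C)c(O[Si](C)(C)C)c1Br
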